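The coupling partner, I take it, is what both substrates compete for in these flasks, and the question is how its 1.30 equiv divide between them.

all flasks: starting material 23 mM
- Monday's: coupling partner 1.3 equiv; second substrate 0.17 equiv; run made earlier
- Thursday's: coupling partner 1.3 equiv; second substrate 2.9 equiv; run made earlier
- north-west: coupling partner 1.30 equiv; second substrate 0.250 equiv; time 12 h
- north-east: coupling partner 1.30 equiv; second substrate 0.500 equiv; time 12 h
- east: coupling partner 1.30 equiv; second substrate 1.00 equiv; time 12 h
- south: coupling partner 1.30 equiv; second substrate 2.00 equiv; time 12 h
- north: coupling partner 1.30 equiv; second substrate 4.00 equiv; time 12 h

| run | time / h | target / % | starting material / % |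
|---|---|---|---|
| Monday's | 1.33 | 70 | 24 |
| Monday's | 3.00 | 82 | 8 |
| Monday's | 4.00 | 87 | 11 |
| Monday's | 6.00 | 87 | 6 |
| Monday's | 8.00 | 91 | 3 |
| Thursday's | 1.33 | 53 | 45 |
| Thursday's | 3.00 | 53 | 43 |
| Thursday's | 4.00 | 52 | 40 |
| Thursday's | 6.00 | 53 | 44 |
| Thursday's | 8.00 | 50 | 44 |

(scatter of a reading: 2 percentage points)

- "hardly changes" means that all values lie within two and a half points (for a concentration: within two and a half percent of the largest)

1. amount of target at the end, in percent of the starting material charged for north-west, north-east, east, south, north, in this order
2. the course of these numbers from the first flask to the last (falls all the way / rises all the way / falls, then rises / rises, then falls / hardly changes)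

Monday's run, with 0.17 equiv of second substrate, climbs to 91 % of target, while Thursday's run, with 2.9 equiv, stands still from its first reading, with 44 % of starting material at the last. I read that stall as the coupling partner used up by the two substrates together. Then two rates matter, the rate at which starting material takes partner and the rate at which second substrate takes it. If each is first order in both reactants, c(coupling partner) stands in both and cancels, so their ratio is S times c(starting material) over c(second substrate), and S, the selectivity factor, is the ratio of the two rate constants. The zero of this scale is S = 1, where the partner takes the substrates as charged. Integrated, S is the logarithm of the fraction of starting material left over the logarithm of the fraction of second substrate left, much as a reactivity ratio is read from conversions. If the stall means that the partner is used up, then on Thursday's last reading the second substrate has taken 0.740 equiv, so I read S = 2.79, with the scatter of that reading in it.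

At the start the ratio is 11.1 in north-west and 0.697 in north, so I expect a falling row. In north the partner, reckoned at its starting share throughout, gives 53.4 % of the starting material reacted, and I expect less, since the ratio falls as the run goes on.

The forecast gives 94 %, 92 %, 83 %, 66 % and 45 %, in its words “a steady fall, flat at first”.

The flasks give 88.4 %, 85.0 %, 74.8 %, 59.7 % and 43.2 %, so the row falls all the way, lower than the forecast in north-west, where the isomer of the product stands at 10.2 %.

    starting material + coupling partner → target (k = 0.980 L mol⁻¹ min⁻¹)
    second substrate + coupling partner → second product (k = 0.340 L mol⁻¹ min⁻¹)
    target ⇌ isomer of the product (K = 0.120, k = 5.90 × 10⁻⁴ min⁻¹)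

With S as read, the 33.4 % of starting material left at the end in south calls for 67.5 % of the second substrate's own charge left, and south holds 68.3 %. The 51.7 % left in north calls for 78.9 %, and north holds 79.6 %, with coupling partner at 0 %. The low target in north is mainly the work of the path from second substrate and coupling partner to second product: with that path taken away, north gives 89.5 % of target instead of 43.2 %.

The runs stem from a simulated flask on assumed constants; scatter was added.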